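**Retrosynthetic overview**
1. Target 23 ⇒ macrocyclic C6 alcohol 20 + (S)-2-methylglycidic acid 22 (O6 acylation last).
2. 20 ⇒ bromomethyl-butenolide (Z)-enal 19: the ten-membered carbocycle is closed at C6–C7, the bond germacrene A synthase forms from farnesyl diphosphate, with the same polarity (C7 nucleophile, C6 electrophile); this also creates the α-methylene lactone and sets C6 and C7.
3. 19 ⇒ furan 17: the 3(2H)-furanone forms as in the presumed biosynthesis, by addition of the C10 hydroxyl to C3 of a 10-hydroxy-1,3-diketone and loss of water; diketone and (Z)-enal are unveiled together by oxidative opening of a 3-methylfuran.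
4. 17 ⇒ vinyl lactone 9 + (Z)-enynol 10 (acetylide acylation, cycloisomerisation to the furan, O8–C12 acylation, RCM to the butenolide).
5. 9 ⇒ (S)-lactic acid (C10) + (S)-glycidol (C8). Ring order: butenolide, then furanone, then carbocycle.

Assumption: germacrane numbering is used (C1 ketone, C3–O–C10 bridge, C4=C5 Z, C6 ester, 8,12-lactone); the SMILES is read as 6R,7R,8S,10R with an (S)-2-methyloxirane-2-carboxylate.

**Step 1**
Reactants: 1 (S)-lactic acid; 2 pivalaldehyde
Product: 3 (2S,5S)-2-tert-butyl-5-methyl-1,3-dioxolan-4-one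
Conditions: TsOH·H2O (cat.), H2SO4 (cat.), pentane, reflux, Dean–Stark; recrystallise from pentane at −78 °C
Reagents that add atoms: none
Why: Acid-catalysed acetalisation (Seebach dioxolanone) gives mainly the cis acetal, which is purified by crystallisation and stores the lactic acid configuration in the new acetal centre.

**Step 2**
Reactants: 4 (S)-glycidol
Product: 5 [(2R)-oxiran-2-yl]methyl trifluoromethanesulfonate
Conditions: Tf2O, 2,6-lutidine, CH2Cl2, −78 °C; cold aqueous wash, solution used at once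
Reagents that add atoms: triflic anhydride, O=S(=O)(OS(=O)(=O)C(F)(F)F)C(F)(F)F
Why: O-sulfonylation of the primary alcohol leaves the stereocentre untouched (the descriptor changes from S to R only through the priority rules).

**Step 3**
Reactants: 3 (2S,5S)-2-tert-butyl-5-methyl-1,3-dioxolan-4-one; 5 [(2R)-oxiran-2-yl]methyl trifluoromethanesulfonate
Product: 7 (2S,5R)-2-tert-butyl-5-methyl-5-{[(2S)-oxiran-2-yl]methyl}-1,3-dioxolan-4-one, via lithium enolate 6 (not isolated)
Conditions: LiN(iPr)2, THF, −78 °C; then 5, −78 → −40 °C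
Reagents that add atoms: none
Why: Seebach alkylation with self-regeneration of the stereocentre: the triflate is displaced by direct SN2 attack on the enolate face anti to the tert-butyl group, which sets the quaternary C10 with retention and carries the glycidol centre (C8) over unchanged.

**Step 4**
Reactants: 7 (2S,5R)-2-tert-butyl-5-methyl-5-{[(2S)-oxiran-2-yl]methyl}-1,3-dioxolan-4-one
Product: 9 (3R,5S)-5-ethenyl-3-hydroxy-3-methyloxolan-2-one, via lithium alkoxide 8 (not isolated)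
Conditions: Me3SI (4 equiv), n-BuLi (3.9 equiv), THF, −10 °C; 7, −10 → 20 °C; H2O
Reagents that add atoms: trimethylsulfonium iodide, C[S+](C)C.[I-]
Why: Sulfonium ylide homologation of a terminal epoxide to an allylic alcohol (attack at CH2, then loss of Me2S) gives the allylic alkoxide, which translactonises onto the dioxolanone carbonyl and expels pivalaldehyde, so C8 and C10 keep their configurations.

**Step 5**
Reactants: 9 (3R,5S)-5-ethenyl-3-hydroxy-3-methyloxolan-2-one; 10 (2Z)-3-methylpent-2-en-4-yn-1-ol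
Product: 13 (3R,5S)-3,5-dihydroxy-3-methyl-1-(3-methylfuran-2-yl)hept-6-en-2-one, via dilithio enynol 11 (not isolated), via ynone triol 12 (not isolated)
Conditions: 10 (2.6 equiv), n-BuLi (5.2 equiv), THF, −78 → −20 °C; 9, −78 → −30 °C; AcOH, −78 °C, aqueous wash; crude 12, DBU (10 mol %), THF, 20 °C
Reagents that add atoms: none
Why: Acetylide acylation by the γ-lactone (addition stops at the lactolate) gives the ynone, whose (Z)-allylic hydroxyl adds 5-exo-dig to C3 (oxa-Michael cycloisomerisation of a (Z)-2-en-4-yn-1-ol) and tautomerises to the furan, which stores C3 to C6 with the cis geometry locked; no stereocentre is touched.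

**Step 6**
Reactants: 13 (3R,5S)-3,5-dihydroxy-3-methyl-1-(3-methylfuran-2-yl)hept-6-en-2-one; 14 2-(bromomethyl)prop-2-enoic acid
Product: 16 (3S,5R)-5-hydroxy-5-methyl-7-(3-methylfuran-2-yl)-6-oxohept-1-en-3-yl 2-(bromomethyl)prop-2-enoate, via acid chloride 15 (not isolated)
Conditions: 14, (COCl)2, DMF (cat.), CH2Cl2, 0 → 20 °C; then 13, 2,6-lutidine, CH2Cl2, −40 → 0 °C
Reagents that add atoms: none
Why: Acylation of the secondary allylic C8 hydroxyl by the acid chloride forms the O8–C12 bond of the future lactone with retention at C8; the tertiary α-ketol hydroxyl is inert and the hindered base does not displace the allylic bromide.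

**Step 7**
Reactants: 16 (3S,5R)-5-hydroxy-5-methyl-7-(3-methylfuran-2-yl)-6-oxohept-1-en-3-yl 2-(bromomethyl)prop-2-enoate
Product: 17 (5S)-3-(bromomethyl)-5-[(2R)-2-hydroxy-2-methyl-4-(3-methylfuran-2-yl)-3-oxobutyl]furan-2(5H)-one
Conditions: second-generation Hoveyda–Grubbs catalyst (7 mol %), toluene (5 mM), 80 °C, argon sparge
Reagents that add atoms: none
Why: Ring-closing metathesis between the vinyl group and the 1,1-disubstituted acrylate closes the five-membered butenolide (C7=C11) with loss of ethene and leaves C8 and C10 untouched.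

**Step 8**
Reactants: 17 (5S)-3-(bromomethyl)-5-[(2R)-2-hydroxy-2-methyl-4-(3-methylfuran-2-yl)-3-oxobutyl]furan-2(5H)-one
Product: 19 (2Z)-3-[(5R)-5-{[(2S)-4-(bromomethyl)-5-oxo-2,5-dihydrofuran-2-yl]methyl}-5-methyl-4-oxo-4,5-dihydrofuran-2-yl]but-2-enal, via open-chain keto enal 18 (not isolated)
Conditions: NBS (1.0 equiv), NaHCO3 (1.1 equiv), THF–H2O (4:1), −20 → 0 °C; then AcOH (cat.), 20 °C
Reagents that add atoms: none
Why: Proposed new method: the one-flask sequence is untested on such a substrate, but NBS/water opening of the 2,3-disubstituted furan (closest known reaction: Achmatowicz-type oxidative furan opening to a (Z)-4-oxo-2-enal) should unveil the 10-hydroxy-1,3-diketone 18, whose tertiary hydroxyl adds to the C3 carbonyl and loses water through the C2 enol (closest known reaction: acid-catalysed cyclodehydration of α′-hydroxy-1,3-diketones to 3(2H)-furanones), the Z geometry of C4=C5 being inherited from the furan ring and no stereocentre being touched.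

**Step 9**
Reactants: 19 (2Z)-3-[(5R)-5-{[(2S)-4-(bromomethyl)-5-oxo-2,5-dihydrofuran-2-yl]methyl}-5-methyl-4-oxo-4,5-dihydrofuran-2-yl]but-2-enal
Product: 20 (4Z,6R,7S,8S,10R)-6-hydroxy-1-oxo-3,10-epoxygermacra-2,4,11(13)-trien-12,8-olide
Conditions: CrCl2 (8 equiv), THF–DMF (10:1), 20 °C, syringe-pump addition of 19 over 12 h (final 1 mM); aqueous work-up
Reagents that add atoms: none
Why: Intramolecular Nozaki–Hiyama allylation: the allylchromium from the bromomethylbutenolide attacks the aldehyde through its γ-carbon C7 in a closed chair transition state (C5 and C8 both equatorial, giving the 6,7-anti adduct) on the butenolide face opposite the C8–C9 bond (trans lactone), closing the carbocycle at C6–C7 and generating the exocyclic methylene.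

**Step 10**
Reactants: 21 [(2R)-2-methyloxiran-2-yl]methanol
Product: 22 (2S)-2-methyloxirane-2-carboxylic acid
Conditions: RuCl3·xH2O (2 mol %), NaIO4 (2.5 equiv), MeCN–EtOAc–H2O, 0 → 20 °C
Reagents that add atoms: water, O; NaIO4 (sodium periodate), [Na+].[O-]I(=O)(=O)=O
Why: RuO4-catalysed (Sharpless) oxidation of the primary alcohol to the acid does not touch the quaternary epoxide carbon (the descriptor changes from R to S only through the priority rules).

**Step 11**
Reactants: 20 (4Z,6R,7S,8S,10R)-6-hydroxy-1-oxo-3,10-epoxygermacra-2,4,11(13)-trien-12,8-olide; 22 (2S)-2-methyloxirane-2-carboxylic acid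
Product: 23 (4Z,6R,7R,8S,10R)-6-{[(2S)-2-methyloxiran-2-yl]carbonyloxy}-1-oxo-3,10-epoxygermacra-2,4,11(13)-trien-12,8-olide (CNP0321429.1)
Conditions: DCC (1.5 equiv), DMAP (10 mol %), CH2Cl2, 0 → 20 °C
Reagents that add atoms: none
Why: Steglich esterification acylates the C6 hydroxyl at oxygen, so C6 and the epoxide centre are retained.

**Compound list**
1 | (S)-lactic acid | C[C@H](O)C(=O)O | starting material
2 | pivalaldehyde | CC(C)(C)C=O | starting material
3 | (2S,5S)-2-tert-butyl-5-methyl-1,3-dioxolan-4-one | C[C@@H]1O[C@H](C(C)(C)C)OC1=O | intermediate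
4 | (S)-glycidol | OC[C@H]1CO1 | starting material
5 | [(2R)-oxiran-2-yl]methyl trifluoromethanesulfonate | O=S(=O)(OC[C@H]1CO1)C(F)(F)F | intermediate
6 | lithium (2S)-2-tert-butyl-5-methyl-1,3-dioxol-4-olate | [Li+].CC1=C([O-])O[C@@H](C(C)(C)C)O1 | intermediate
7 | (2S,5R)-2-tert-butyl-5-methyl-5-{[(2S)-oxiran-2-yl]methyl}-1,3-dioxolan-4-one | C[C@]1(C[C@H]2CO2)O[C@H](C(C)(C)C)OC1=O | intermediate
8 | lithium (2S)-1-[(2S,4R)-2-tert-butyl-4-methyl-5-oxo-1,3-dioxolan-4-yl]but-3-en-2-olate | [Li+].C[C@]1(C[C@H]([O-])C=C)O[C@H](C(C)(C)C)OC1=O | intermediate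
9 | (3R,5S)-5-ethenyl-3-hydroxy-3-methyloxolan-2-one | C[C@@]1(O)C[C@@H](C=C)OC1=O | intermediate
10 | (2Z)-3-methylpent-2-en-4-yn-1-ol | C#C/C(C)=C\CO | starting material
11 | dilithium (2Z)-3-methylpent-2-en-4-yn-5-id-1-olate | [Li+].[Li+].[C-]#C/C(C)=C\C[O-] | intermediate
12 | (2Z,7R,9S)-1,7,9-trihydroxy-3,7-dimethylundeca-2,10-dien-4-yn-6-one | C=C[C@@H](O)C[C@@](C)(O)C(=O)C#C/C(C)=C\CO | intermediate
13 | (3R,5S)-3,5-dihydroxy-3-methyl-1-(3-methylfuran-2-yl)hept-6-en-2-one | C=C[C@@H](O)C[C@@](C)(O)C(=O)Cc1occc1C | intermediate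
14 | 2-(bromomethyl)prop-2-enoic acid | OC(=O)C(=C)CBr | starting material
15 | 2-(bromomethyl)prop-2-enoyl chloride | ClC(=O)C(=C)CBr | intermediate
16 | (3S,5R)-5-hydroxy-5-methyl-7-(3-methylfuran-2-yl)-6-oxohept-1-en-3-yl 2-(bromomethyl)prop-2-enoate | C=C[C@@H](OC(=O)C(=C)CBr)C[C@@](C)(O)C(=O)Cc1occc1C | intermediate
17 | (5S)-3-(bromomethyl)-5-[(2R)-2-hydroxy-2-methyl-4-(3-methylfuran-2-yl)-3-oxobutyl]furan-2(5H)-one | BrCC1=C[C@H](C[C@@](C)(O)C(=O)Cc2occc2C)OC1=O | intermediate
18 | (5S)-3-(bromomethyl)-5-[(2R,6Z)-2-hydroxy-2,6-dimethyl-3,5,8-trioxooct-6-en-1-yl]furan-2(5H)-one | BrCC1=C[C@H](C[C@@](C)(O)C(=O)CC(=O)/C(C)=C\C=O)OC1=O | intermediate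
19 | (2Z)-3-[(5R)-5-{[(2S)-4-(bromomethyl)-5-oxo-2,5-dihydrofuran-2-yl]methyl}-5-methyl-4-oxo-4,5-dihydrofuran-2-yl]but-2-enal | BrCC1=C[C@H](C[C@@]2(C)OC(=CC2=O)/C(C)=C\C=O)OC1=O | intermediate
20 | (4Z,6R,7S,8S,10R)-6-hydroxy-1-oxo-3,10-epoxygermacra-2,4,11(13)-trien-12,8-olide | C=C1C(=O)O[C@H]2C[C@@]3(C)OC(=CC3=O)/C(C)=C\[C@@H](O)[C@H]12 | intermediate
21 | [(2R)-2-methyloxiran-2-yl]methanol | OC[C@]1(C)CO1 | starting material
22 | (2S)-2-methyloxirane-2-carboxylic acid | OC(=O)[C@]1(C)CO1 | intermediate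
23 | (4Z,6R,7R,8S,10R)-6-{[(2S)-2-methyloxiran-2-yl]carbonyloxy}-1-oxo-3,10-epoxygermacra-2,4,11(13)-trien-12,8-olide | C=C1C(=O)O[C@H]2C[C@@]3(C)OC(=CC3=O)/C(C)=C\[C@@H](OC(=O)[C@]3(C)CO3)[C@H]12 | target

**Step count**
Total: 11 steps. Longest linear sequence: 9 steps (1, 3, 4, 5, 6, 7, 8, 9, 11); steps 2 and 10 are side branches.

**Three steps most likely to fail**

Step 9 (ring closure at C6–C7). The strained bicyclic transition state may favour the other chair/boat arrangement and give the C6 epimer, besides oligomers or attack on the C1 carbonyl. The fallback moves the setting of C6 from the ring closure to the esterification. It sets out from 19: the allylation is run as before and the epimeric alcohol, (4Z,6S,7S,8S,10R)-6-hydroxy-1-oxo-3,10-epoxygermacra-2,4,11(13)-trien-12,8-olide F8, is isolated. F8 is then coupled with 22 under Mitsunobu conditions (PPh3, DIAD, toluene, 0 °C), which inverts C6 while installing the ester, and the route is rejoined at 23.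

Step 8 (furan to furanone enal). Over-oxidation at the active C2 methylene or an aldol closure of 18 onto the aldehyde may compete with the cyclodehydration. The fallback forms the C10–O–C3 bond by oxidative spiroketalisation and releases the aldehyde in a separate step. It sets out from 17: Br2, NaHCO3, MeOH, −40 °C (Clauson-Kaas-type alkoxylation with internal trapping by the C10 hydroxyl) gives the isolable (2R)-2-{[(2S)-4-(bromomethyl)-5-oxo-2,5-dihydrofuran-2-yl]methyl}-7-methoxy-2,9-dimethyl-1,6-dioxaspiro[4.4]non-8-en-3-one F7. Dilute aqueous trifluoroacetic acid in THF then hydrolyses the acetal, and β-elimination of the spiro C–O bond through the C2 enol comes back to 19.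

Step 5 (acetylide addition and furan formation). The C10 hydroxyl may compete with the C6 hydroxyl for C3 and give furanone/furan mixtures. The fallback makes the furanone directly and carries C6 as a silyl ether. It sets out from 9 and 10: 10 is silylated (TBSCl, imidazole) to tert-butyl(dimethyl){[(2Z)-3-methylpent-2-en-4-yn-1-yl]oxy}silane F1. Its lithium acetylide opens 9 to (2Z,7R,9S)-1-{[tert-butyl(dimethyl)silyl]oxy}-7,9-dihydroxy-3,7-dimethylundeca-2,10-dien-4-yn-6-one F2, where only the C10 hydroxyl can reach C3. K2CO3 in MeOH closes it 5-endo-dig to (2R)-5-[(2Z)-4-{[tert-butyl(dimethyl)silyl]oxy}but-2-en-2-yl]-2-[(2S)-2-hydroxybut-3-en-1-yl]-2-methylfuran-3(2H)-one F3. Acylation with 15 and 2,6-lutidine gives (2S)-1-{(2R)-5-[(2Z)-4-{[tert-butyl(dimethyl)silyl]oxy}but-2-en-2-yl]-2-methyl-3-oxo-2,3-dihydrofuran-2-yl}but-3-en-2-yl 2-(bromomethyl)prop-2-enoate F4. RCM gives (5S)-3-(bromomethyl)-5-({(2R)-5-[(2Z)-4-{[tert-butyl(dimethyl)silyl]oxy}but-2-en-2-yl]-2-methyl-3-oxo-2,3-dihydrofuran-2-yl}methyl)furan-2(5H)-one F5. HF·pyridine gives (5S)-3-(bromomethyl)-5-({(2R)-5-[(2Z)-4-hydroxybut-2-en-2-yl]-2-methyl-3-oxo-2,3-dihydrofuran-2-yl}methyl)furan-2(5H)-one F6, and Dess–Martin periodinane comes back to 19.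

**Further compounds**
F1 | step 5 | tert-butyl(dimethyl){[(2Z)-3-methylpent-2-en-4-yn-1-yl]oxy}silane | C#C/C(C)=C\CO[Si](C)(C)C(C)(C)C
F2 | step 5 | (2Z,7R,9S)-1-{[tert-butyl(dimethyl)silyl]oxy}-7,9-dihydroxy-3,7-dimethylundeca-2,10-dien-4-yn-6-one | C=C[C@@H](O)C[C@@](C)(O)C(=O)C#C/C(C)=C\CO[Si](C)(C)C(C)(C)C
F3 | step 5 | (2R)-5-[(2Z)-4-{[tert-butyl(dimethyl)silyl]oxy}but-2-en-2-yl]-2-[(2S)-2-hydroxybut-3-en-1-yl]-2-methylfuran-3(2H)-one | C=C[C@@H](O)C[C@@]1(C)OC(=CC1=O)/C(C)=C\CO[Si](C)(C)C(C)(C)C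
F4 | step 5 | (2S)-1-{(2R)-5-[(2Z)-4-{[tert-butyl(dimethyl)silyl]oxy}but-2-en-2-yl]-2-methyl-3-oxo-2,3-dihydrofuran-2-yl}but-3-en-2-yl 2-(bromomethyl)prop-2-enoate | C=C[C@@H](OC(=O)C(=C)CBr)C[C@@]1(C)OC(=CC1=O)/C(C)=C\CO[Si](C)(C)C(C)(C)C
F5 | step 5 | (5S)-3-(bromomethyl)-5-({(2R)-5-[(2Z)-4-{[tert-butyl(dimethyl)silyl]oxy}but-2-en-2-yl]-2-methyl-3-oxo-2,3-dihydrofuran-2-yl}methyl)furan-2(5H)-one | BrCC1=C[C@H](C[C@@]2(C)OC(=CC2=O)/C(C)=C\CO[Si](C)(C)C(C)(C)C)OC1=O
F6 | step 5 | (5S)-3-(bromomethyl)-5-({(2R)-5-[(2Z)-4-hydroxybut-2-en-2-yl]-2-methyl-3-oxo-2,3-dihydrofuran-2-yl}methyl)furan-2(5H)-one | BrCC1=C[C@H](C[C@@]2(C)OC(=CC2=O)/C(C)=C\CO)OC1=O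
F7 | step 8 | (2R)-2-{[(2S)-4-(bromomethyl)-5-oxo-2,5-dihydrofuran-2-yl]methyl}-7-methoxy-2,9-dimethyl-1,6-dioxaspiro[4.4]non-8-en-3-one (mixture at C5 and C7) | BrCC1=C[C@H](C[C@@]2(C)OC3(CC2=O)OC(OC)C=C3C)OC1=O
F8 | step 9 | (4Z,6S,7S,8S,10R)-6-hydroxy-1-oxo-3,10-epoxygermacra-2,4,11(13)-trien-12,8-olide | C=C1C(=O)O[C@H]2C[C@@]3(C)OC(=CC3=O)/C(C)=C\[C@H](O)[C@H]12
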